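The route rests on cutting the two diaryl ether bonds from the C4 oxygen of ring D to C1 of ring E and from the C4 oxygen of ring E to C1 of ring F. Rings E and F are 4-oxy-3,5-dioxygenated phenyl units bound through C1, which is the pattern of syringic acid with a carboxyl on C1 that can leave as CO2. A single anodic decarboxylative phenol coupling should therefore graft both rings onto a tetramer ABCD, a nonamethyl ether with one free hydroxyl on C4 of ring D, which is built beforehand by iterative copper-catalysed diaryl ether synthesis. Exhaustive demethylation then gives the target.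

Key step: step 8

Lettering: rings run A to F from the 2,4,6-trioxygenated end ring to the 3,4,5-trioxygenated end ring; in every ring C4 is the oxygen-bearing carbon flanked by two oxygenated carbons and C1 is the oxygen-bearing carbon para to it.

Assumption: the three starting phenols and the acid are taken as purchasable, and the free polyphenol, which is sensitive to air, is handled under argon with degassed solvents.

Step 1
Reactants: 1 4-bromo-2,6-dimethoxyphenol
Product: 2 2-(benzyloxy)-5-bromo-1,3-dimethoxybenzene
Conditions: BnBr, K2CO3, DMF, 50 °C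
Reagents that add atoms: benzyl bromide, BrCc1ccccc1
Why: Williamson ether synthesis on an acidic phenol masks the hydroxyl that must later become the nucleophilic chain end.

Step 2
Reactants: 3 2,4,6-trimethoxyphenol; 2 2-(benzyloxy)-5-bromo-1,3-dimethoxybenzene
Product: 4 dimer AB benzyl ether
Conditions: CuI (10 mol %), picolinic acid (20 mol %), K3PO4, DMSO, 100 °C, Ar
Reagents that add atoms: none
Why: Ullmann-type diaryl ether synthesis, in which the CuI–picolinic acid catalyst is suited to di-ortho-substituted phenoxides and the C–Br carbon of 2 has no ortho substituent, so the oxygen of 3 should be arylated to join C4–O of ring A to C1 of ring B.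

Step 3
Reactants: 4 dimer AB benzyl ether
Product: 5 dimer AB phenol
Conditions: H2 (1 atm), 10% Pd/C, EtOAc–MeOH, rt
Reagents that add atoms: none
Why: Hydrogenolysis of the benzyl ether frees the C4 hydroxyl of ring B while methyl aryl ethers and diaryl ethers are inert.

Step 4
Reactants: 5 dimer AB phenol; 2 2-(benzyloxy)-5-bromo-1,3-dimethoxybenzene
Product: 6 trimer ABC benzyl ether
Conditions: CuI (10 mol %), picolinic acid (20 mol %), K3PO4, DMSO, 100 °C, Ar
Reagents that add atoms: none
Why: The same Ullmann-type diaryl ether synthesis should apply, since the reacting 2,6-dimethoxyphenoxide of 5 has the same local environment as that of 3.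

Step 5
Reactants: 6 trimer ABC benzyl ether
Product: 7 trimer ABC phenol
Conditions: H2 (1 atm), 10% Pd/C, EtOAc–MeOH, rt
Reagents that add atoms: none
Why: Hydrogenolysis of the single benzyl ether frees the C4 hydroxyl of ring C without touching the other ether bonds.

Step 6
Reactants: 7 trimer ABC phenol; 2 2-(benzyloxy)-5-bromo-1,3-dimethoxybenzene
Product: 8 tetramer ABCD benzyl ether
Conditions: CuI (10 mol %), picolinic acid (20 mol %), K3PO4, DMSO, 100 °C, Ar
Reagents that add atoms: none
Why: A third Ullmann-type diaryl ether synthesis of the same kind joins C4–O of ring C to C1 of ring D, the reacting centres being unchanged from steps 2 and 4.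

Step 7
Reactants: 8 tetramer ABCD benzyl ether
Product: 9 tetramer ABCD phenol
Conditions: H2 (1 atm), 10% Pd/C, EtOAc–THF, rt
Reagents that add atoms: none
Why: Hydrogenolysis of the benzyl ether gives the free C4 hydroxyl of ring D that the key step needs.

Step 8
Reactants: 9 tetramer ABCD phenol; 10 syringic acid (2.0 equiv)
Product: 12 hexamer ABCDEF phenol, via pentamer ABCDE phenol 11 (not isolated)
Conditions: graphite-felt anode, Pt cathode, undivided cell, anode potential held at the foot of the phenol wave (set by cyclic voltammetry of 9), n-Bu4NBF4, 2,6-lutidine, 4 Å MS, MeCN–CH2Cl2, 0 °C, Ar; 10 in MeCN–2,6-lutidine by syringe pump; stop near 4 F per mol of 9; aq NaHCO3 wash; preparative chromatography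
Reagents that add atoms: none
Why: Proposed new method: at a potential where only the phenols are oxidised, with 2,6-lutidine as proton acceptor, 9 and the slowly fed 10 both give phenoxyl radicals, and the persistent, para-blocked chain radical should bond through oxygen to C1 of the syringate radical, giving a 4-aryloxy-4-carboxycyclohexa-2,5-dienone that irreversibly loses CO2 and rearomatises to pentamer phenol 11, which is oxidised and extended once more in the same way to 12. The closest known reaction type is the oxidative, enzyme-mediated decarboxylative polymerisation of 4-hydroxy-3,5-dimethoxybenzoic acid to poly(2,6-dimethoxy-1,4-phenylene oxide), here moved to an anode and to a discrete chain with a limited feed. No ring is closed and no stereocentre is formed. The step needs oxygen-to-para-carbon coupling in place of carbon–carbon coupling, which the substrate secures because every carbon of high spin density in 10 and in ring D of 9 is substituted and only C1 of 10 carries a group that can leave as CO2. It also needs a stop after two additions, which is statistical and is approached by keeping the chain phenol in excess over the slowly added acid, limiting the charge and following the chain-length distribution by HPLC, with acid-terminated self-coupling products of 10 removed by the hydrogencarbonate wash and recovered 9 and 11 resubmitted. The dry, non-nucleophilic medium should suppress trapping of over-oxidised chain ends as quinones and limit quinone-ketal redistribution of chain lengths.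

Step 9
Reactants: 12 hexamer ABCDEF phenol
Product: 13 target polyphenol CNP0187343.0
Conditions: BBr3 (about 2 equiv per OMe), CH2Cl2, −78 °C to rt, Ar; then H2O, 0 °C; reversed-phase chromatography with degassed, acidified solvents
Reagents that add atoms: none
Why: Lewis-acid cleavage of aryl methyl ethers with BBr3 should remove all thirteen methyl groups as bromomethane while the diaryl ether bonds, which cannot form a stabilised leaving group, stay intact.

Compound list
1 | 4-bromo-2,6-dimethoxyphenol | COc1cc(Br)cc(OC)c1O | starting material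
2 | 2-(benzyloxy)-5-bromo-1,3-dimethoxybenzene | COc1cc(Br)cc(OC)c1OCc1ccccc1 | intermediate
3 | 2,4,6-trimethoxyphenol | COc1cc(OC)c(O)c(OC)c1 | starting material
4 | dimer AB benzyl ether, 2-[4-(benzyloxy)-3,5-dimethoxyphenoxy]-1,3,5-trimethoxybenzene | COc1cc(OC)c(Oc2cc(OC)c(OCc3ccccc3)c(OC)c2)c(OC)c1 | intermediate
5 | dimer AB phenol, 2,6-dimethoxy-4-(2,4,6-trimethoxyphenoxy)phenol | COc1cc(OC)c(Oc2cc(OC)c(O)c(OC)c2)c(OC)c1 | intermediate
6 | trimer ABC benzyl ether: 2,4,6-trimethoxyphenyl (ring A) – O – 3,5-dimethoxy-1,4-phenylene (ring B) – O – 4-(benzyloxy)-3,5-dimethoxyphenyl (ring C) | COc1cc(OC)c(Oc2cc(OC)c(Oc3cc(OC)c(OCc4ccccc4)c(OC)c3)c(OC)c2)c(OC)c1 | intermediate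
7 | trimer ABC phenol: as 6 with free hydroxyl on C4 of ring C | COc1cc(OC)c(Oc2cc(OC)c(Oc3cc(OC)c(O)c(OC)c3)c(OC)c2)c(OC)c1 | intermediate
8 | tetramer ABCD benzyl ether: chain A–O–B–O–C–O–D, rings B and C 3,5-dimethoxy-1,4-phenylene, ring D 4-(benzyloxy)-3,5-dimethoxyphenyl | COc1cc(OC)c(Oc2cc(OC)c(Oc3cc(OC)c(Oc4cc(OC)c(OCc5ccccc5)c(OC)c4)c(OC)c3)c(OC)c2)c(OC)c1 | intermediate
9 | tetramer ABCD phenol: nonamethyl ether with free hydroxyl on C4 of ring D | COc1cc(OC)c(Oc2cc(OC)c(Oc3cc(OC)c(Oc4cc(OC)c(O)c(OC)c4)c(OC)c3)c(OC)c2)c(OC)c1 | intermediate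
10 | syringic acid, 4-hydroxy-3,5-dimethoxybenzoic acid | COc1cc(C(=O)O)cc(OC)c1O | starting material
11 | pentamer ABCDE phenol: undecamethyl ether with free hydroxyl on C4 of ring E | COc1cc(OC)c(Oc2cc(OC)c(Oc3cc(OC)c(Oc4cc(OC)c(Oc5cc(OC)c(O)c(OC)c5)c(OC)c4)c(OC)c3)c(OC)c2)c(OC)c1 | intermediate (formed in the flask in step 8, not isolated)
12 | hexamer ABCDEF phenol: tridecamethyl ether with free hydroxyl on C4 of ring F | COc1cc(OC)c(Oc2cc(OC)c(Oc3cc(OC)c(Oc4cc(OC)c(Oc5cc(OC)c(Oc6cc(OC)c(O)c(OC)c6)c(OC)c5)c(OC)c4)c(OC)c3)c(OC)c2)c(OC)c1 | intermediate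
13 | CNP0187343.0, the fully hydroxylated hexamer (no stereocentres) | Oc1cc(O)c(Oc2cc(O)c(Oc3cc(O)c(Oc4cc(O)c(Oc5cc(O)c(Oc6cc(O)c(O)c(O)c6)c(O)c5)c(O)c4)c(O)c3)c(O)c2)c(O)c1 | target

Total step count: 9. Longest linear sequence: 9 steps (1 to 13).

Steps most likely to fail

Step 8. Chain growth may not stop at two additions, the acid may be consumed by self-coupling, and the chain may be cut or scrambled by over-oxidation and quinone-ketal exchange. The fallback uses only known chemistry and sets out from 9. Coupling of 9 with 2 under the CuI–picolinic acid conditions of step 6 should give the pentamer ABCDE benzyl ether F1. Hydrogenolysis over Pd/C then gives pentamer phenol 11, isolated this time. A second coupling with 2 gives the hexamer ABCDEF benzyl ether F2, and its hydrogenolysis comes back to the route at 12.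

Step 9. Some of the thirteen ethers may resist cleavage, and the free polyphenol may oxidise in air during isolation. The fallback sets out from 12 and changes the isolation to a derivatise-and-release sequence. After the BBr3 treatment the crude product is not isolated but acetylated directly (Ac2O, pyridine) to the air-stable tetradecaacetate F3. This is purified on silica, where incompletely demethylated material can be separated and resubmitted. Acid-catalysed methanolysis (AcCl in degassed MeOH, rt, Ar) then releases the polyphenol and comes back to the route at 13.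

Step 6. The electron-rich bromide may react only slowly with the large, hindered phenoxide, so that conversion stalls and bromine is lost reductively. The fallback sets out from 7 and replaces copper catalysis by addition–elimination. SNAr of the phenoxide of 7 on purchased 4-fluoro-2,6-dimethoxybenzaldehyde (COc1cc(F)cc(OC)c1C=O; K2CO3, DMF, 110 °C) should give the tetramer ABCD aldehyde F4. Baeyer–Villiger oxidation (mCPBA, NaHCO3, CH2Cl2, 0 °C) converts it to the tetramer ABCD aryl formate F5. Hydrolysis (KOH, MeOH–H2O) comes back to the route at 9, so steps 6 and 7 are both bypassed.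

Further compounds
F1 | step 8 | pentamer ABCDE benzyl ether | COc1cc(OC)c(Oc2cc(OC)c(Oc3cc(OC)c(Oc4cc(OC)c(Oc5cc(OC)c(OCc6ccccc6)c(OC)c5)c(OC)c4)c(OC)c3)c(OC)c2)c(OC)c1
F2 | step 8 | hexamer ABCDEF benzyl ether | COc1cc(OC)c(Oc2cc(OC)c(Oc3cc(OC)c(Oc4cc(OC)c(Oc5cc(OC)c(Oc6cc(OC)c(OCc7ccccc7)c(OC)c6)c(OC)c5)c(OC)c4)c(OC)c3)c(OC)c2)c(OC)c1
F3 | step 9 | tetradecaacetate of the target | CC(=O)Oc1cc(OC(C)=O)c(Oc2cc(OC(C)=O)c(Oc3cc(OC(C)=O)c(Oc4cc(OC(C)=O)c(Oc5cc(OC(C)=O)c(Oc6cc(OC(C)=O)c(OC(C)=O)c(OC(C)=O)c6)c(OC(C)=O)c5)c(OC(C)=O)c4)c(OC(C)=O)c3)c(OC(C)=O)c2)c(OC(C)=O)c1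
F4 | step 6 | tetramer ABCD aldehyde (formyl on C4 of ring D) | COc1cc(OC)c(Oc2cc(OC)c(Oc3cc(OC)c(Oc4cc(OC)c(C=O)c(OC)c4)c(OC)c3)c(OC)c2)c(OC)c1
F5 | step 6 | tetramer ABCD aryl formate (formyloxy on C4 of ring D) | COc1cc(OC)c(Oc2cc(OC)c(Oc3cc(OC)c(Oc4cc(OC)c(OC=O)c(OC)c4)c(OC)c3)c(OC)c2)c(OC)c1
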